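The constants used here are made up, and the outcome is calculated.

The ratio of product to substrate that the enzyme steps tend towards is 4.42, and the set-ups below differ in how much of that pool of free substrate and product goes to homo dimer.

    substrate + enzyme ⇌ complex (K1 = 276 M⁻¹, k1 = 1.95 × 10⁵ M⁻¹ min⁻¹)
    complex ⇌ enzyme + product (K2 = 0.016 M, k2 = 1370 min⁻¹)
    2 substrate → homo dimer (k3 = 0.836 M⁻¹ min⁻¹)

the same everywhere: enzyme 3.9 µM
- maple: substrate 39 mM (fed, over 3.20 h); time 4.0 h; a stirred flask in which substrate is dosed at a steady rate over 3.20 h without added volume, worked up at 4.0 h
- birch: substrate 39 mM; time 4.0 h; everything together in a closed stirred flask, run for 4.0 h
- larch: substrate 39 mM; a single well-mixed tank run continuously and read at steady state, 4.0 h in it on average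

- percent here means substrate units held: one homo dimer counts as two
- for a step with 2 of a species take k times the square, and two of it per event
- the stated concentrations are those of everything mixed, before any reaction; amounts are the same in each set-up
- the feed brings no volume worth counting
- run time (maple): 4.0 h

- order of the set-ups by the amount of product at the outlet or at the end, in percent of the substrate put in, highest first (maple / birch / larch)
- amount of product at the outlet or at the end, in percent of the substrate put in, maple
- amount of product at the outlet or at the end, in percent of the substrate put in, birch
- amount of product at the outlet or at the end, in percent of the substrate put in, larch

My reckoning assumes that the enzyme holds this ratio, so product is 81.5% of the pool and homo dimer drains the pool through the square of the substrate. Dividing the drain rate at the full charge by the supply rate, charge over time, removes time and leaves the drain number 0.534. It is twice the homo dimer rate constant times charge and run time, over the square of one plus the ratio.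

In a closed flask the pool falls to one part in one plus this number. In the tank, the pool fraction x obeys 1 − x = N x². In the dosed flask the squared concentration averages a third of its final value during dosing, so the number shrinks. Maple gives 65.3% and larch 58.9%. Birch stays below 53.2%, and the order is maple > larch > birch.

Is one number enough? The enzyme's top speed of 5.34 mM min⁻¹ is far above the maple feed of 0.203 mM min⁻¹. Birch, however, starts with its whole charge as substrate, which loses 2.54 mM min⁻¹ to homo dimer, more than the 0.0867 mM min⁻¹ that the held ratio gives for the same pool, and at top speed the enzyme needs about 7.30 min to turn that charge over, so the birch figure is a ceiling.

The forecast gives maple > larch > birch, with 64.7% for maple, 47.4% for birch and 56.2% for larch, on the ground that homo dimer formation “slowly drains the pool”. Its birch and larch figures lie below mine.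

The simulation gives maple > larch > birch, with 64.7%, 47.1% and 56.2% in the same flask order as above: maple, birch, larch. For birch, a drain number of 0.534 puts half of the turnover to homo dimer up to the asked time at 1.58 h, but the flask has done that half by 0.326 h, earlier than the number says, and its product stands under the ceiling. Birch left until 2.5 h has a drain number of 0.333 and so a ceiling of 61.1%; that flask gives 53.0%.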